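Ring carbons are numbered C1–C11 in the order of the target SMILES (C1 bears the angelate). Everything rests on the C4–C5 bond, which joins the methyl-bearing quaternary carbon to the cyclobutane CH beside the enone carbonyl. With C3 at the ketone level, C4 and C5 are the two α-carbons of a 1,4-diketone (C3, C6), two donor carbons. Their oxidative enolate coupling in a cis-fused cycloheptanone/3-methylcyclohexenone bicycle closes with one bond both the cyclobutane and the cyclohexenone ring C4–C5–C6–C7–C8–C9 of the bicyclo[3.1.1]heptenone and sets the quaternary centre. The precursor is a 6-7-fused epoxy diketone whose convex-face epoxide later relays the three oxygenated centres.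

Key step: step 12

Assumption: compounds 1, 3, 7, 22 and 26 are bought (26 as the enantiopure (R)-acid); in the tricyclic compounds the two faces of the C1–C2–C3 segment are called the C9 face and the C5 face after the cyclobutane carbon they lie over, and C4 is carried as an epimer mixture from step 6 until it is planarised in step 12.

Step 1
Reactants: 1 methyl 3,3-dimethylpent-4-enoate
Product: 2 3,3-dimethylpent-4-enal
Conditions: (i-Bu)2AlH (1.05 equiv), CH2Cl2, −78 °C; MeOH, aq. Rochelle salt
Reagents that add atoms: none
Why: Partial ester reduction with (i-Bu)2AlH stops at the aldehyde because the tetrahedral aluminium alkoxide survives at −78 °C until work-up; no stereocentre is involved.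

Step 2
Reactants: 2 3,3-dimethylpent-4-enal; 3 pent-1-en-3-one
Product: 4 (S)-2-(2-methylbut-3-en-2-yl)-5-oxoheptanal
Conditions: (S)-α,α-diphenylprolinol trimethylsilyl ether (10 mol %), ethyl 3,4-dihydroxybenzoate (20 mol %), neat, 4 °C
Reagents that add atoms: none
Why: Enamine-catalysed asymmetric Michael addition of an aldehyde to an enone, in which the diaryl(silyloxy)methyl group shields one face of the E-enamine so that the enone adds to the other, which for this substituent pattern should give the (S)-aldehyde (future C10).

Step 3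
Reactants: 4 (S)-2-(2-methylbut-3-en-2-yl)-5-oxoheptanal
Product: 5 (R)-2-methyl-4-(2-methylbut-3-en-2-yl)cyclohex-2-en-1-one
Conditions: LiOH (0.2 equiv), i-PrOH, rt
Reagents that add atoms: none
Why: Intramolecular aldol condensation of the 1,5-keto aldehyde (the ethyl-ketone CH2 attacks the aldehyde) closes the cyclohexenone, and the hindered stereocentre is carried over unchanged (the descriptor changes only through the priority rules).

Step 4
Reactants: 5 (R)-2-methyl-4-(2-methylbut-3-en-2-yl)cyclohex-2-en-1-one
Product: 6 (1R,4R)-2-methyl-4-(2-methylbut-3-en-2-yl)cyclohex-2-en-1-ol (1,4-trans)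
Conditions: NaBH4, CeCl3·7H2O, MeOH, −78 °C
Reagents that add atoms: none
Why: Luche 1,2-reduction, in which axial hydride delivery to the half-chair with the tert-alkyl group pseudo-equatorial should give mainly the pseudo-equatorial, 1,4-trans allylic alcohol.

Step 5
Reactants: 6 (1R,4R)-2-methyl-4-(2-methylbut-3-en-2-yl)cyclohex-2-en-1-ol; 7 propanoic acid
Product: 8 (1S,4R)-2-methyl-4-(2-methylbut-3-en-2-yl)cyclohex-2-en-1-yl propanoate (1,4-cis)
Conditions: PPh3, DIAD, THF, 0 °C to rt
Reagents that add atoms: none
Why: Mitsunobu esterification proceeds with SN2 inversion at the carbinol carbon, so the trans-alcohol gives the cis-propanoate whose C–O bond lies on the ring face where the next C–C bond is needed.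

Step 6
Reactants: 8 (1S,4R)-2-methyl-4-(2-methylbut-3-en-2-yl)cyclohex-2-en-1-yl propanoate
Product: 11 2-[(1S,6R)-2-methyl-6-(2-methylbut-3-en-2-yl)cyclohex-2-en-1-yl]propanoic acid (ring substituents cis; C4 epimers), via silyl ketene acetal 9 (not isolated), via trimethylsilyl ester 10 (not isolated)
Conditions: LiN(i-Pr)2, Me3SiCl, Et3N, THF, −78 °C to 60 °C; aq. HCl
Reagents that add atoms: none
Why: The Ireland–Claisen [3,3]-sigmatropic rearrangement is suprafacial, so the propanoate α-carbon (future C4) is delivered to C9 on the face of the departing oxygen, cis to the tert-alkyl group on C10, while the ring double bond moves to C7=C8.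

Step 7
Reactants: 11 2-[(1S,6R)-2-methyl-6-(2-methylbut-3-en-2-yl)cyclohex-2-en-1-yl]propanoic acid
Product: 13 N-methoxy-N-methyl-2-[(1S,6R)-2-methyl-6-(2-methylbut-3-en-2-yl)cyclohex-2-en-1-yl]propanamide, via N-acylimidazole 12 (not isolated)
Conditions: 1,1'-carbonyldiimidazole, CH2Cl2, rt; then MeNH(OMe)·HCl
Reagents that add atoms: N,O-dimethylhydroxylamine hydrochloride, CNOC.Cl
Why: Acyl-imidazole activation followed by aminolysis gives the Weinreb amide without touching the ring stereocentres.

Step 8
Reactants: 13 N-methoxy-N-methyl-2-[(1S,6R)-2-methyl-6-(2-methylbut-3-en-2-yl)cyclohex-2-en-1-yl]propanamide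
Product: 14 4-[(1S,6R)-2-methyl-6-(2-methylbut-3-en-2-yl)cyclohex-2-en-1-yl]pent-1-en-3-one
Conditions: CH2=CHMgBr, THF, 0 °C; cold aq. NH4Cl
Reagents that add atoms: vinylmagnesium bromide, C=C[Mg]Br
Why: Grignard addition to a Weinreb amide stops at the ketone because the magnesium chelate of the tetrahedral adduct survives until work-up, giving the vinyl ketone (C3=O, future C2).

Step 9
Reactants: 14 4-[(1S,6R)-2-methyl-6-(2-methylbut-3-en-2-yl)cyclohex-2-en-1-yl]pent-1-en-3-one
Product: 15 cis-fused bicyclic enone (seven-membered ring C9–C4(Me)–C3(=O)–C2=C1–C11(Me)2–C10 fused at C9–C10 to the cyclohexene C9–C8(Me)=C7–C6H2–C5H2–C10; H9 and H10 cis)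
Conditions: second-generation Hoveyda–Grubbs catalyst (5 mol %), toluene (0.005 M), 80 °C
Reagents that add atoms: none
Why: Ring-closing olefin metathesis between the vinyl ketone and the 1,1-dimethylallyl group, held cis on C9 and C10, closes the cycloheptenone with loss of ethene while the trisubstituted ring olefin stays inert.

Step 10
Reactants: 15 cis-fused bicyclic enone
Product: 16 C1–C2 epoxide of 15 (epoxide oxygen on the convex face, anti to the six-membered ring)
Conditions: 30% H2O2, NaOH (cat.), MeOH, 0 °C
Reagents that add atoms: hydrogen peroxide, OO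
Why: Weitz–Scheffer nucleophilic epoxidation, in which hydroperoxide adds to C1 from the convex face of the cis-fused bicycle, so the oxygen sits on what becomes the C9 face of the tricycle and C2 is made non-enolisable.

Step 11
Reactants: 16 bicyclic epoxy ketone
Product: 17 bicyclic epoxy enedione (16 with C6 oxidised: ring C6(=O)–C7=C8(Me); C3 epoxy ketone unchanged)
Conditions: Pd(OH)2 on carbon (5 mol %), t-BuOOH (5 equiv), K2CO3, CH2Cl2, 4 °C
Reagents that add atoms: tert-butyl hydroperoxide, CC(C)(C)OO
Why: Palladium-catalysed allylic C–H oxidation with tert-butyl hydroperoxide (peroxyl-radical chain) converts the allylic CH2 next to the vinylic CH (C6) into the enone carbonyl, the usual site for 1-methylcyclohexenes, and leaves the epoxy ketone alone.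

Step 12
Reactants: 17 bicyclic epoxy enedione
Product: 19 tricyclic epoxy diketone (new C4–C5 bond; cyclobutane C4–C5–C10–C9; ketones at C3 and C6; C7=C8; 1,2-epoxide oxygen on the C9 face), via bis(trimethylsilyl enol ether) 18 (not isolated)
Conditions: LiN(i-Pr)2 (2.5 equiv), Me3SiCl (6 equiv, present from the start), THF, −78 °C; evaporate, take up in MeCN; (NH4)2Ce(NO3)6 (2.2 equiv), NaHCO3, MeCN, −30 °C, high dilution
Reagents that add atoms: none
Why: Kinetic deprotonation with in situ silylation gives the bis(silyl enol ether) 18 (the C3 ketone can enolise only towards C4 because C2 is an epoxide carbon, the enone is deprotonated at its α′-carbon C5, and silyl trapping should outrun intramolecular aldol addition); tetravalent cerium then removes one electron from the siloxydiene, the radical cation is attacked at C5 by the C4 terminus of the second enol ether, and a second oxidation with loss of both silyl groups leaves the 1,4-diketone. The closest known reaction type is the oxidative coupling of ketone enolates or silyl enol ethers to 1,4-diketones, used here intramolecularly. The one new bond C4–C5 closes the cyclobutane in a 4-exo mode relative to the C3=C4 enol ether and at the same time bridges C9 and C5 of the existing six-membered ring by the single atom C4, which creates the ring C4–C5–C6–C7–C8–C9 of the bicyclo[3.1.1]heptenone. Both new stereocentres (quaternary C4 and C5) are dictated by the cis ring fusion: C4 hangs on C9 and C5 on C10, so the bond can form only on the face of the seven-membered ring that carries the six-membered ring, which leaves the methyl group outside and the C6 carbonyl under the cyclobutane. The step needs C–C rather than C–O coupling and intramolecular rather than intermolecular reaction; the single enolisable position on each ketone, the proximity of the pseudo-axial C4 to C5 and high dilution are what should secure this.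

Step 13
Reactants: 19 tricyclic epoxy diketone
Product: 21 tricyclic allylic alcohol (C1–OH on the C9 face; C2=C3; C6 enone), via epoxy hydrazone 20 (not isolated)
Conditions: N2H4·H2O (2 equiv), AcOH (cat.), MeOH, 0 °C to rt
Reagents that add atoms: none
Why: Wharton transposition, in which the α,β-epoxy hydrazone fragments to a vinyl diazene that loses N2, giving the C2=C3 olefin and the C1 carbinol with its C–O bond untouched; the non-conjugated epoxy ketone should condense with hydrazine before the hindered enone.

Step 14
Reactants: 21 tricyclic allylic alcohol; 22 angelic acid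
Product: 24 C1 angelate of 21, via angelic 2,4,6-trichlorobenzoic anhydride 23 (not isolated)
Conditions: 2,4,6-trichlorobenzoyl chloride, Et3N, toluene, rt; then 21, 80 °C
Reagents that add atoms: none
Why: Mixed-anhydride (Yamaguchi-type) esterification run without a nucleophilic catalyst, conditions under which angelic acid is transferred to hindered alcohols with the Z double bond retained.

Step 15
Reactants: 24 C1 angelate of 21
Product: 25 C2,C3-diol of 24 (both hydroxyls on the C5 face; 1,2-trans and 2,3-cis)
Conditions: OsO4 (5 mol %), N-methylmorpholine N-oxide, acetone/H2O, rt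
Reagents that add atoms: osmium tetroxide, O=[Os](=O)(=O)=O; N-methylmorpholine N-oxide, C[N+]1([O-])CCOCC1; water, O
Why: Catalytic osmium tetroxide syn-dihydroxylation of the only unconjugated olefin, from the face anti to the allylic angelate (the usual sense for allylic esters), which places both new hydroxyls on the C5 face.

Step 16
Reactants: 25 C2,C3-diol; 26 (R)-2-methylbutanoic acid
Product: 27 CNP0206166.1 (C1 angelate, C2 (R)-2-methylbutanoate, C3 free hydroxyl)
Conditions: EDC·HCl, DMAP (cat.), CH2Cl2, 0 °C
Reagents that add atoms: none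
Why: Steglich esterification, in which the C2 hydroxyl should be acylated in preference to the C3 hydroxyl because the latter is neopentyl-like (flanked by the quaternary C4), and the acid's α-stereocentre is preserved at 0 °C.

Compound list
1 | methyl 3,3-dimethylpent-4-enoate | COC(=O)CC(C)(C)C=C | starting material
2 | 3,3-dimethylpent-4-enal | O=CCC(C)(C)C=C | intermediate
3 | pent-1-en-3-one (ethyl vinyl ketone) | CCC(=O)C=C | starting material
4 | (S)-2-(2-methylbut-3-en-2-yl)-5-oxoheptanal | O=C[C@@H](CCC(=O)CC)C(C)(C)C=C | intermediate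
5 | (R)-2-methyl-4-(2-methylbut-3-en-2-yl)cyclohex-2-en-1-one | CC1=C[C@H](C(C)(C)C=C)CCC1=O | intermediate
6 | (1R,4R)-2-methyl-4-(2-methylbut-3-en-2-yl)cyclohex-2-en-1-ol (trans) | O[C@@H]1CC[C@@H](C(C)(C)C=C)C=C1C | intermediate
7 | propanoic acid | CCC(=O)O | starting material
8 | (1S,4R)-2-methyl-4-(2-methylbut-3-en-2-yl)cyclohex-2-en-1-yl propanoate (cis) | CCC(=O)O[C@H]1CC[C@@H](C(C)(C)C=C)C=C1C | intermediate
9 | trimethylsilyl ketene acetal of 8 (double-bond geometry not specified) | CC=C(O[Si](C)(C)C)O[C@H]1CC[C@@H](C(C)(C)C=C)C=C1C | intermediate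
10 | trimethylsilyl 2-[(1S,6R)-2-methyl-6-(2-methylbut-3-en-2-yl)cyclohex-2-en-1-yl]propanoate (C4 epimers) | C[Si](C)(C)OC(=O)C(C)[C@H]1C(C)=CCC[C@H]1C(C)(C)C=C | intermediate
11 | 2-[(1S,6R)-2-methyl-6-(2-methylbut-3-en-2-yl)cyclohex-2-en-1-yl]propanoic acid (C4 epimers) | OC(=O)C(C)[C@H]1C(C)=CCC[C@H]1C(C)(C)C=C | intermediate
12 | N-acylimidazole of 11 | O=C(n1ccnc1)C(C)[C@H]1C(C)=CCC[C@H]1C(C)(C)C=C | intermediate
13 | N-methoxy-N-methyl amide of 11 | CON(C)C(=O)C(C)[C@H]1C(C)=CCC[C@H]1C(C)(C)C=C | intermediate
14 | 4-[(1S,6R)-2-methyl-6-(2-methylbut-3-en-2-yl)cyclohex-2-en-1-yl]pent-1-en-3-one (C4 epimers) | C=CC(=O)C(C)[C@H]1C(C)=CCC[C@H]1C(C)(C)C=C | intermediate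
15 | cis-fused bicyclic enone (C3=O, C1=C2, C7=C8; C4 epimers) | O=C1C(C)[C@H]2C(C)=CCC[C@H]2C(C)(C)C=C1 | intermediate
16 | bicyclic epoxy ketone (C1–C2 epoxide on the convex face; C4 epimers) | O=C1C(C)[C@H]2C(C)=CCC[C@H]2C(C)(C)[C@@H]3O[C@H]13 | intermediate
17 | bicyclic epoxy enedione (C3 epoxy ketone, C6 enone; C4 epimers) | O=C1C(C)[C@H]2C(C)=CC(=O)C[C@H]2C(C)(C)[C@@H]3O[C@H]13 | intermediate
18 | bis(trimethylsilyl enol ether) of 17 (C3(OSiMe3)=C4 and C5=C6(OSiMe3)–C7=C8) | C[Si](C)(C)OC1=C(C)[C@H]2C(C)=CC(O[Si](C)(C)C)=C[C@H]2C(C)(C)[C@@H]3O[C@H]13 | intermediate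
19 | tricyclic epoxy diketone (C4–C5 bond formed; epoxide oxygen on the C9 face) | O=C1[C@@]2(C)[C@@H]3C(=O)C=C(C)[C@H]2[C@@H]3C(C)(C)[C@@H]4O[C@H]14 | intermediate
20 | C3 hydrazone of 19 | NN=C1[C@@]2(C)[C@@H]3C(=O)C=C(C)[C@H]2[C@@H]3C(C)(C)[C@@H]4O[C@H]14 | intermediate
21 | tricyclic allylic alcohol (C1–OH on the C9 face, C2=C3, C6 enone) | O[C@@H]1C=C[C@@]2(C)[C@@H]3C(=O)C=C(C)[C@H]2[C@@H]3C1(C)C | intermediate
22 | angelic acid ((Z)-2-methylbut-2-enoic acid) | C/C=C(/C)C(=O)O | starting material
23 | angelic 2,4,6-trichlorobenzoic anhydride | C/C=C(/C)C(=O)OC(=O)c1c(Cl)cc(Cl)cc1Cl | intermediate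
24 | C1 angelate of 21 | C/C=C(/C)C(=O)O[C@@H]1C=C[C@@]2(C)[C@@H]3C(=O)C=C(C)[C@H]2[C@@H]3C1(C)C | intermediate
25 | C1 angelate C2,C3-diol (hydroxyls on the C5 face) | C/C=C(/C)C(=O)O[C@@H]1[C@@H](O)[C@@H](O)[C@@]2(C)[C@@H]3C(=O)C=C(C)[C@H]2[C@@H]3C1(C)C | intermediate
26 | (R)-2-methylbutanoic acid | CC[C@@H](C)C(=O)O | starting material
27 | CNP0206166.1 | C/C=C(/C)C(=O)O[C@@H]1[C@@H](OC(=O)[C@H](C)CC)[C@@H](O)[C@@]2(C)[C@@H]3C(=O)C=C(C)[C@H]2[C@@H]3C1(C)C | target

Total step count: 16. Longest linear sequence: 16 steps (from 1).

Steps most likely to fail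

Step 12. The one-electron coupling may be diverted into intermolecular coupling, C–O bond formation, simple desilylation or acid-promoted epoxide opening, because closure of a strained four-membered ring from a radical cation is slow. The fallback makes the same bond in two-electron mode and sets out from 18 (prepared as in step 12). N-bromosuccinimide (1 equiv, THF, −78 °C) should brominate the more electron-rich siloxydiene at C5 and give the C5-bromo enone silyl enol ether F1, in which the C3 silyl enol ether is kept. Bu4N Ph3SiF2 in THF then releases the C3/C4 enolate regiospecifically, and this enolate displaces the C5 bromide in a 4-exo-tet alkylation of the kind used to close pinane-type bicyclo[3.1.1]heptanones; the route is rejoined at 19.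

Step 13. Hydrazine may condense competitively with the C6 enone carbonyl, or hydrazone formation at the hindered C3 ketone may be too slow, so that the transposition stalls or gives mixtures. The fallback sets out from 19 and avoids hydrazine. SmI2 (THF/MeOH, −90 °C) cleaves the C2–O bond of the epoxy ketone to give the β-hydroxy ketone F2. Et3SiCl/imidazole gives the triethylsilyl ether F3. KN(SiMe3)2 and PhNTf2 (THF, −78 °C) give the C2=C3 enol triflate F4; C2 is the only enolisable position, since the enone is flanked by bridgeheads. Pd(OAc)2, PPh3, Bu3N and HCO2H (DMF, 60 °C) reduce the triflate to the olefin, the silyl ether F5. HF·pyridine removes the silyl group and the route is rejoined at 21.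

Step 14. Activation of angelic acid may be accompanied by Z-to-E isomerisation to the tiglate, and acylation of the neopentyl-type C1 alcohol may be sluggish. The fallback builds the Z double bond after the acylation and sets out from 21. Esterification with 2-[bis(2,2,2-trifluoroethoxy)phosphoryl]propanoic acid (DCC, DMAP, CH2Cl2) gives the phosphonate ester F6. Still–Gennari olefination (KN(SiMe3)2, 18-crown-6, THF, −78 °C; acetaldehyde) then forms the Z-configured 2-methylbut-2-enoate, and the route is rejoined at 24.

Further compounds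
F1 | step 12 | C5-bromo enone retaining the C3 trimethylsilyl enol ether (C5 epimers) | C[Si](C)(C)OC1=C(C)[C@H]2C(C)=CC(=O)C(Br)[C@H]2C(C)(C)[C@@H]3O[C@H]13
F2 | step 13 | tricyclic β-hydroxy ketone (C1–OH on the C9 face, C2H2, C3=O) | O=C1[C@@]2(C)[C@@H]3C(=O)C=C(C)[C@H]2[C@@H]3C(C)(C)[C@H](O)C1
F3 | step 13 | triethylsilyl ether of F2 | O=C1[C@@]2(C)[C@@H]3C(=O)C=C(C)[C@H]2[C@@H]3C(C)(C)[C@H](O[Si](CC)(CC)CC)C1
F4 | step 13 | C2=C3 enol triflate of F3 | O=S(=O)(OC1[C@@]2(C)[C@@H]3C(=O)C=C(C)[C@H]2[C@@H]3C(C)(C)[C@H](O[Si](CC)(CC)CC)C=1)C(F)(F)F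
F5 | step 13 | triethylsilyl ether of 21 | CC[Si](CC)(CC)O[C@@H]1C=C[C@@]2(C)[C@@H]3C(=O)C=C(C)[C@H]2[C@@H]3C1(C)C
F6 | step 14 | 2-[bis(2,2,2-trifluoroethoxy)phosphoryl]propanoate of 21 | CC(C(=O)O[C@@H]1C=C[C@@]2(C)[C@@H]3C(=O)C=C(C)[C@H]2[C@@H]3C1(C)C)P(=O)(OCC(F)(F)F)OCC(F)(F)F
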